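## The problem

Atom numbers follow the target SMILES: C1 (CHOAc), C2, C3 (CMeOAc), C4, C5 (ring-fusion CH), C6, C7 (C=O), C8=C9, C10, C11, N12 (NMe), C13–C15, C16 (quaternary). Ring A is C1–C5 with C16, ring B is C5–C8 with C16, ring C is C8–C16.

- The target is a cis-fused hydrindanone (rings A and B share C5–C16) whose ketone α-carbon C8 and angular carbon C16 are bridged by a nine-membered N-methyl azonine. The bridge starts with an exocyclic enone C8=C9 in which C10 is trans to C7, so the alkene is cis inside ring C.
- There are four stereocentres: the all-carbon quaternary C16, and C1, C3 and C5 on ring A. On ring A the C1 and C3 oxygens and the two ring B bonds (C5–C6, C16–C8) lie on one face; the C3 methyl, C5–H and the C15 chain lie on the other.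
- C16 is the hub. Once set it can direct C5 (ring fusion) and, together with C1, the tertiary carbinol C3. C1 is a plain secondary carbinol that a chiral reagent can set and that can then direct C16.
- The C7 ketone has two α-methylenes, C6 and C8, and only C8 may be functionalised.
- Three groups are fragile. The tertiary acetate at C3 ionises in acid. The δ-amino enone is a vinylogous Mannich base, open to amine elimination, conjugate addition and E/Z drift. The basic amine interferes with acylation and metal chemistry. Acetates and azonine therefore belong at the end.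
- The enabling feature is the C1 oxygen: it sits on the carbon next to C16 and is cis to ring B, so C5, C4, O, C1 and C16 can be a temporary five-membered ring. Ring B is then the cyclopentenone of an allyl propargyl ether, with alkyne C5≡C6, 1,1-disubstituted alkene C16=C8 and CO as C7.

## Retrosynthesis

**Acetates last.** Target 29 is cut at both ester C–O bonds to diol 28. The tertiary acetate would not survive the acid needed for carbamate removal, and acetates do not tolerate the enolate chemistry at C8. Diol 28 comes from its bis(triethylsilyl) ether 27; the silyl groups are kept through ring closure so that the C1 oxygen cannot alkylate at C13.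

**Azonine at N12–C13.** Ring C is opened at N12–C13 to amino chloride 25 (closing through iodide 26). Cutting N12–C11 instead would put a leaving group δ to the enone and invite 1,4-elimination. Cutting C8=C9 would need a β-amino aldehyde and a nine-membered aldol condensation. The chosen cut needs only a primary chloride that can ride through the whole route, and the E-enone holds C10 cis to C16 so both chains point the same way. Amine 25 comes from Boc carbamate 23.

**C8=C9 by aldol and dehydration, C5 by hydrogenation in between.** Enone 23 is cut at C8=C9 to aldehyde 18 and bicyclic enone 17, via aldol 20, hydrogenation product 21 and mesylate 22. The order is forced. While C5=C6 is present, C6 is vinylic and only C8 can be enolised, so the aldol comes first. The C8 alkylidene must not exist during hydrogenation, so dehydration comes after. C16 bears no hydrogen, so elimination can only go toward C9.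

**Ring A at C3–C4.** Silyl ether 17 is the protected form of diol 16, which is cut at C3–C4 to keto enone 15 (vinylogous aldol). This cut uses C4 as the γ-carbon of the ring B enone and C3 as a methyl ketone. It creates the tertiary carbinol and ring A together and leaves the enone in place for the next steps. A cut at C4–C5 or C1–C16 would break the quaternary centre or the link to ring B.

**Unmasking C3 and C4.** Ketone 15 comes from alkene 13 by oxidative cleavage of a 2-methylallyl group, a base-stable masked acetonyl unit. Alkene 13 comes from oxabicycle 11 by reconnecting C4 to the C1 oxygen. In the forward sense this ether C–O bond is γ to the enone carbonyl and is cleaved reductively, releasing the C1 hydroxyl and turning C4 into the enone's γ-methyl.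

**Key disconnection.** Oxabicyclic enone 11 is cut at C5–C16, C6–C7 and C7–C8 to enyne 9 and CO (Pauson–Khand, through cobalt complex 10). Two rings, three C–C bonds and the quaternary centre disappear, leaving an acyclic ether with one stereocentre. The forward reaction must insert a 1,1-disubstituted alkene and transmit C1 to C16.

**Acyclic precursor.** Enyne 9 is the propargyl ether (from bromide 8) of alcohol 7. Alcohol 7 is cut at C1–C2 to enal 4 and 2-methylallylmagnesium chloride 5 (asymmetric allylboration through borinate 6). Enal 4 is the α-methylenation product of 5-chloropentanal 2 with formaldehyde 3, and 2 comes from 5-chloropentan-1-ol 1.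

## Roads not taken

**Alternative 1:** ring-closing metathesis of the azonine at C14–C15.
- Cut and key step: the C14=C15 alkene of A1 is cut back to diene A2, which carries a vinyl group on C16 and an N-allyl group. The amine is masked as its ammonium tosylate and closed with the second-generation Grubbs catalyst, losing ethylene.
- Merits: this is probably the more dependable way to a nine-membered unsaturated azacycle. It tolerates the acetates, so acetylation need not be last, and it avoids a medium-ring SN2 reaction.
- Weak points: the C16 vinyl group is neopentylic and slow to engage. A1 then needs hydrogenation of C14=C15 beside the conjugated C8=C9. The plan is silent on the harder problem of ring B and C16, and a C16 vinyl group would make the cyclocarbonylation partner a diene.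
- Comparison: for ring C alone this road is at least as good. The chosen plan sets against it that its key step solves C16 and ring B, that the C13 chloride costs nothing to carry, and that no post-closure reduction is needed.

**Alternative 2:** one-carbon insertion into a dichlorocyclobutanone.
- Cut and key step: C5–C6 and C6–C7 are cut. Cyclobutanone A4 (from dichloroketene and a ring A cyclohexene) is expanded with diazomethane, the non-chlorinated carbon migrating, to give A3.
- Merits: the suprafacial ketene cycloaddition fixes the cis ring fusion at C5 and C16 without a hydrogenation, and the gem-dichloride marks C8 for a regiospecific zinc enolate. On both counts it is better than the chosen plan, which relies on a facially selective hydrogenation and on the enone to distinguish C8 from C6.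
- Weak points: A3 has no oxygen at C1, only a C1=C2 alkene, and hydrating a 1,2-disubstituted alkene next to the quaternary centre with the right regio- and stereochemistry is unsolved. Facial control of the ketene addition rests on the remote C3 centre. An enantioenriched ring A with the tertiary carbinol must be made first. Diazomethane and a dechlorination are added.
- Comparison: the chosen plan makes C1 first and uses its oxygen as the tether, so the C1 problem never arises; it pays with a substrate-controlled hydrogenation.

**Alternative 3:** catalytic asymmetric Diels–Alder for ring A and C16.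
- Cut and key step: C1–C16 and C4–C5 are cut. Silyloxy diene A6 and enal A7 combine under a chiral oxazaborolidinium Lewis acid to give A5.
- Merits: C1, C5 and C16 are set in one catalytic step, more stereocentres per step than the chosen key step, and with a catalytic rather than stoichiometric chiral source.
- Weak points: ring B is still missing. The ester carbon (C6) and formyl carbon (C8) of A5 must be joined through an extra carbon C7, which costs several redox and C–C steps. C3 has to come from Markovnikov hydration of the C2=C3 alkene with uncertain facial control. A7 is a hindered, geometry-sensitive Z enal.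
- Comparison: this road is better for ring A stereochemistry. The chosen plan is shorter to the full hydrindanone, because one step gives ring B, C16 and the handle for ring A.

Key step: step 5

## Route

Remark: atom labels C1–C16 are those defined above. 2-Methylallylmagnesium chloride (5) and tert-butyl methyl(3-oxopropyl)carbamate (18) are taken as purchasable. The C8 and C9 centres of 20–22 form as mixtures and are erased in step 12.

Step 1
Reactants: 1 5-chloropentan-1-ol
Product: 2 5-chloropentanal
Conditions: TEMPO (10 mol%), PhI(OAc)2, CH2Cl2, rt
Reagents that add atoms: none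
Why: TEMPO-catalysed oxidation of a primary alcohol stops at the aldehyde, and the primary chloride is inert.

Step 2
Reactants: 2 5-chloropentanal; 3 formaldehyde (37% aq.)
Product: 4 5-chloro-2-methylidenepentanal
Conditions: pyrrolidine (10 mol%), propionic acid (10 mol%), i-PrOH, 45 °C
Reagents that add atoms: none
Why: Amine/acid-catalysed α-methylenation (Mannich condensation, then loss of the amine) of an α-unbranched aldehyde; it installs the C16=C8 alkene.

Step 3
Reactants: 4 5-chloro-2-methylidenepentanal; 5 2-methylallylmagnesium chloride
Product: 7 (4S)-8-chloro-2-methyl-5-methylideneoct-1-en-4-ol, via diisopinocampheylborinate 6 (not isolated)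
Conditions: (−)-Ipc2BOMe, 5, Et2O, −78 °C to rt; then 4, −78 °C; NaOH, H2O2
Reagents that add atoms: none
Why: Brown allylboration with the 2-methylallyl borane; the chair Zimmerman–Traxler transition state of the reagent derived from (+)-α-pinene adds to the Si face of the enal, which for an alkenyl aldehyde gives the (S)-carbinol C1. Addition is 1,2 only.

Step 4
Reactants: 7 (4S)-8-chloro-2-methyl-5-methylideneoct-1-en-4-ol; 8 3-bromoprop-1-yne
Product: 9 (4S)-8-chloro-2-methyl-5-methylidene-4-(prop-2-yn-1-yloxy)oct-1-ene
Conditions: NaH, 8, Bu4NI (cat.), THF/DMF, 0 °C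
Reagents that add atoms: none
Why: Williamson etherification; propargyl bromide is far more reactive than the pendant primary chloride, so O-propargylation should outrun six-membered ether formation at 0 °C.

Step 5
Reactants: 9 (4S)-8-chloro-2-methyl-5-methylidene-4-(prop-2-yn-1-yloxy)oct-1-ene
Product: 11 (3S,3aR)-3a-(3-chloropropyl)-3-(2-methylprop-2-en-1-yl)-1,3,3a,4-tetrahydro-5H-cyclopenta[c]furan-5-one, via alkyne–Co2(CO)6 complex 10 (not isolated)
Conditions: Co2(CO)8 (1.1 equiv), CH2Cl2, rt; then NMO (8 equiv), 0 °C to rt
Reagents that add atoms: dicobalt octacarbonyl, Co2(CO)8, O=C=[Co](=C=O)(=C=O)(=C=O)[Co](=C=O)(=C=O)(=C=O)=C=O (one carbonyl ligand becomes C7=O)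
Why: Co2(CO)8 (zerovalent cobalt) binds the terminal alkyne as complex 10 with loss of two CO; NMO oxidises off one more CO and frees a site for the C16=C8 alkene. The alkene inserts into the cobalt–carbon bond at the internal alkyne carbon (C5–C16), CO inserts, and reductive elimination forms C6–C7 and C7–C8. The closest known reaction is the amine-oxide-promoted intramolecular Pauson–Khand reaction of allyl propargyl ethers with 1,1-disubstituted alkenes, which gives angularly substituted 3-oxabicyclo[3.3.0]octenones. The oxacycle closes in the insertion step in a 5-exo sense across the three-atom C4–O–C1 tether; ring B closes by the [2+2+1] union of C5≡C6, C16=C8 and CO. C16 is controlled by C1: in the envelope-like insertion geometry the 2-methylallyl group on C1 sits on the convex face, cis to the chloropropyl chain, which gives (3S,3aR). Regiochemistry is fixed by the tether, and the terminal alkyne leaves C6 as CH. The step must choose between two 1,1-disubstituted alkenes; the allylic one closes a five-membered ring and should react much faster than the homoallylic one, which would need a six-membered ring.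

Step 6
Reactants: 11 (3S,3aR)-3a-(3-chloropropyl)-3-(2-methylprop-2-en-1-yl)-1,3,3a,4-tetrahydro-5H-cyclopenta[c]furan-5-one
Product: 13 (4R)-4-(3-chloropropyl)-4-[(1S)-1-hydroxy-3-methylbut-3-en-1-yl]-3-methylcyclopent-2-en-1-one, via exo-methylene ketone 12 (not isolated)
Conditions: SmI2 (2.5 equiv), MeOH, THF, −78 °C; then DBU (cat.), CH2Cl2, rt
Reagents that add atoms: none
Why: SmI2 (divalent samarium) reduces the enone, and the ether C4–O bond γ to the carbonyl is expelled as the C1 alkoxide, the vinylogous form of α-alkoxy ketone cleavage. α-Protonation of the dienolate gives 12 and base conjugates it to the β-methyl enone 13. The alkyl chloride and isolated alkenes are inert to SmI2 without HMPA.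

Step 7
Reactants: 13 (4R)-4-(3-chloropropyl)-4-[(1S)-1-hydroxy-3-methylbut-3-en-1-yl]-3-methylcyclopent-2-en-1-one
Product: 15 (4R)-4-(3-chloropropyl)-4-[(1S)-1-hydroxy-3-oxobutyl]-3-methylcyclopent-2-en-1-one, via vicinal diol 14 (not isolated)
Conditions: OsO4 (2 mol%), NaIO4 (4 equiv), 2,6-lutidine, dioxane/H2O, rt
Reagents that add atoms: osmium tetroxide, O=[Os](=O)(=O)=O (catalytic oxygen carrier); sodium periodate, [Na+].[O-]I(=O)(=O)=O (terminal oxidant that resupplies the oxygen)
Why: Lemieux–Johnson oxidation; OsO4 dihydroxylates the electron-rich 1,1-disubstituted alkene much faster than the electron-poor enone, and NaIO4 cleaves the diol to the C3 methyl ketone.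

Step 8
Reactants: 15 (4R)-4-(3-chloropropyl)-4-[(1S)-1-hydroxy-3-oxobutyl]-3-methylcyclopent-2-en-1-one
Product: 16 (5S,7S,7aR)-7a-(3-chloropropyl)-5,7-dihydroxy-5-methyl-1,4,5,6,7,7a-hexahydro-2H-inden-2-one
Conditions: LiCl, DBU, MeCN, 0 °C to rt
Reagents that add atoms: none
Why: Intramolecular vinylogous aldol addition under soft enolisation; only the γ-hydrogens at C4 are acidic enough for DBU, so neither C8 nor the methyl ketone is enolised and no alkoxide forms to attack the chloride. C4 adds to C3 through a chair (C4–C5–C16–C1–C2–C3) in which Li+ bridges the C1 hydroxyl and the C3 carbonyl, placing the new oxygen axial and cis to the C1 oxygen with methyl equatorial. This cis-diol is also the more stable epimer if the addition is reversible.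

Step 9
Reactants: 16 (5S,7S,7aR)-7a-(3-chloropropyl)-5,7-dihydroxy-5-methyl-1,4,5,6,7,7a-hexahydro-2H-inden-2-one
Product: 17 (5S,7S,7aR)-7a-(3-chloropropyl)-5-methyl-5,7-bis(triethylsilyloxy)-1,4,5,6,7,7a-hexahydro-2H-inden-2-one
Conditions: Et3SiOTf (3 equiv), 2,6-lutidine, CH2Cl2, −78 to 0 °C
Reagents that add atoms: triethylsilyl trifluoromethanesulfonate, CC[Si](CC)(CC)OS(=O)(=O)C(F)(F)F
Why: Silyl triflate with lutidine silylates secondary and tertiary hydroxyls alike. The ethers are needed for the enolate step, shield one face in step 11 and block O-alkylation in step 14.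

Step 10
Reactants: 17 (5S,7S,7aR)-7a-(3-chloropropyl)-5-methyl-5,7-bis(triethylsilyloxy)-1,4,5,6,7,7a-hexahydro-2H-inden-2-one; 18 tert-butyl methyl(3-oxopropyl)carbamate
Product: 20 C8 aldol adduct: 17 bearing a 1-hydroxy-3-[(tert-butoxycarbonyl)(methyl)amino]propyl group at C8 (mixture at C8 and C9), via cross-conjugated lithium enolate 19 (not isolated)
Conditions: LiN(i-Pr)2 (1.1 equiv), THF, −78 °C; then 18, −78 °C; aq. NH4Cl
Reagents that add atoms: none
Why: Kinetic deprotonation of a cyclic enone occurs at α′ (C8), because C6 is vinylic and γ-deprotonation at C4 is slower; aldol addition to 18 forms C8–C9. Both new centres are removed in step 12.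

Step 11
Reactants: 20 C8 aldol adduct
Product: 21 cis-fused hydrindanone: 20 with C5=C6 saturated and C5–H cis to the C16 chloropropyl chain
Conditions: H2 (1 atm), 10% Pd/C, EtOAc, rt
Reagents that add atoms: none
Why: Heterogeneous hydrogenation of the trisubstituted enone; the face of C5 on the side of C1 is covered by ring A and the two axial silyloxy groups at C1 and C3, so hydrogen arrives from the chloropropyl face and gives the cis ring fusion. EtOAc spares the silyl ethers; the alkyl chloride and carbamate are inert.

Step 12
Reactants: 21 cis-fused hydrindanone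
Product: 23 (E)-enone: 21 dehydrated to C8=C9 with C10 trans to C7, via C9 mesylate 22 (not isolated)
Conditions: MsCl, Et3N, CH2Cl2, 0 °C; then DBU, rt
Reagents that add atoms: none
Why: Mesylation then E1cB elimination through the C8 enolate; C16 has no hydrogen, so the alkene can only form toward C9. The E isomer (C10 away from the carbonyl) is expected and is the one needed for ring closure.

Step 13
Reactants: 23 (E)-enone
Product: 25 secondary amine: 23 with NHMe in place of N(Me)Boc, via trimethylsilyl carbamate 24 (not isolated)
Conditions: Me3SiOTf, 2,6-lutidine, CH2Cl2, 0 °C; then MeOH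
Reagents that add atoms: none
Why: Silyl-triflate-mediated Boc cleavage (loss of the tert-butyl cation from the O-silylated carbamate, then methanolysis and decarboxylation) leaves the triethylsilyl ethers and the enone intact, whereas protic acid would strip the ethers.

Step 14
Reactants: 25 secondary amine
Product: 27 azonine: tricyclic N-methyl amine with N12–C13 closed and both triethylsilyl ethers in place, via primary iodide 26 (not isolated)
Conditions: NaI (3 equiv), K2CO3, MeCN (2 mM), 70 °C
Reagents that add atoms: none
Why: Finkelstein exchange then intramolecular SN2 N-alkylation at high dilution; the E-enone holds C10 cis to C16, and the quaternary centre keeps the two chains on the same side. The silyl ethers keep the C1 oxygen from competing.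

Step 15
Reactants: 27 azonine bis(triethylsilyl) ether
Product: 28 azonine diol (C1–OH and C3–OH free)
Conditions: HF·pyridine, THF/pyridine, 0 °C to rt
Reagents that add atoms: none
Why: Fluoride-driven desilylation removes the secondary and tertiary silyl ethers without touching the enone; the amine is merely protonated.

Step 16
Reactants: 28 azonine diol
Product: 29 target diacetate (CNP0386920.1)
Conditions: Ac2O (10 equiv), DMAP (0.5 equiv), Et3N, CH2Cl2, 40 °C
Reagents that add atoms: acetic anhydride, CC(=O)OC(C)=O
Why: DMAP-catalysed acyl transfer acetylates the secondary and the tertiary hydroxyl; the tertiary amine cannot be acylated irreversibly. The step is last because the tertiary acetate is acid-labile.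

## Compound list

1 | 5-chloropentan-1-ol | OCCCCCCl | starting material
2 | 5-chloropentanal | O=CCCCCCl | intermediate
3 | formaldehyde | C=O | starting material
4 | 5-chloro-2-methylidenepentanal | C=C(CCCCl)C=O | intermediate
5 | 2-methylallylmagnesium chloride | C=C(C)C[Mg]Cl | starting material
6 | diisopinocampheylborinate of 7 | C=C(C)C[C@H](OB([C@@H]1C[C@@H]2C[C@H]([C@H]1C)C2(C)C)[C@@H]1C[C@@H]2C[C@H]([C@H]1C)C2(C)C)C(=C)CCCCl | intermediate (not isolated)
7 | (4S)-8-chloro-2-methyl-5-methylideneoct-1-en-4-ol | C=C(C)C[C@H](O)C(=C)CCCCl | intermediate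
8 | 3-bromoprop-1-yne | C#CCBr | starting material
9 | (4S)-8-chloro-2-methyl-5-methylidene-4-(prop-2-yn-1-yloxy)oct-1-ene | C#CCO[C@@H](CC(C)=C)C(=C)CCCCl | intermediate
10 | hexacarbonyldicobalt complex of the alkyne of 9 | O=C=[Co]12(=C=O)(=C=O)[Co]3(=C=O)(=C=O)(=C=O)C1([H])C23CO[C@@H](CC(C)=C)C(=C)CCCCl | intermediate (not isolated)
11 | (3S,3aR)-3a-(3-chloropropyl)-3-(2-methylprop-2-en-1-yl)-1,3,3a,4-tetrahydro-5H-cyclopenta[c]furan-5-one | C=C(C)C[C@@H]1OCC2=CC(=O)C[C@@]12CCCCl | intermediate
12 | (4R)-4-(3-chloropropyl)-4-[(1S)-1-hydroxy-3-methylbut-3-en-1-yl]-3-methylidenecyclopentan-1-one | C=C(C)C[C@H](O)[C@]1(CCCCl)CC(=O)CC1=C | intermediate (not isolated)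
13 | (4R)-4-(3-chloropropyl)-4-[(1S)-1-hydroxy-3-methylbut-3-en-1-yl]-3-methylcyclopent-2-en-1-one | C=C(C)C[C@H](O)[C@]1(CCCCl)CC(=O)C=C1C | intermediate
14 | (4R)-4-(3-chloropropyl)-3-methyl-4-[(1S)-1,3,4-trihydroxy-3-methylbutyl]cyclopent-2-en-1-one (both epimers at the new carbinol) | CC(O)(CO)C[C@H](O)[C@]1(CCCCl)CC(=O)C=C1C | intermediate (not isolated)
15 | (4R)-4-(3-chloropropyl)-4-[(1S)-1-hydroxy-3-oxobutyl]-3-methylcyclopent-2-en-1-one | CC(=O)C[C@H](O)[C@]1(CCCCl)CC(=O)C=C1C | intermediate
16 | (5S,7S,7aR)-7a-(3-chloropropyl)-5,7-dihydroxy-5-methyl-1,4,5,6,7,7a-hexahydro-2H-inden-2-one | O[C@H]1C[C@@](C)(O)CC2=CC(=O)C[C@]21CCCCl | intermediate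
17 | (5S,7S,7aR)-7a-(3-chloropropyl)-5-methyl-5,7-bis(triethylsilyloxy)-1,4,5,6,7,7a-hexahydro-2H-inden-2-one | CC[Si](CC)(CC)O[C@H]1C[C@@](C)(O[Si](CC)(CC)CC)CC2=CC(=O)C[C@]21CCCCl | intermediate
18 | tert-butyl methyl(3-oxopropyl)carbamate | CN(CCC=O)C(=O)OC(C)(C)C | starting material
19 | lithium enolate of 17 (C7–OLi, C7=C8) | CC[Si](CC)(CC)O[C@H]1C[C@@](C)(O[Si](CC)(CC)CC)CC2=CC(O[Li])=C[C@]21CCCCl | intermediate (not isolated)
20 | C8 aldol adduct of 17 and 18 (C8 and C9 mixed) | CC[Si](CC)(CC)O[C@H]1C[C@@](C)(O[Si](CC)(CC)CC)CC2=CC(=O)C(C(O)CCN(C)C(=O)OC(C)(C)C)[C@]21CCCCl | intermediate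
21 | cis-fused hydrindanone from 20 (C5–H cis to the chloropropyl chain) | CC[Si](CC)(CC)O[C@H]1C[C@@](C)(O[Si](CC)(CC)CC)C[C@H]2CC(=O)C(C(O)CCN(C)C(=O)OC(C)(C)C)[C@]21CCCCl | intermediate
22 | C9 methanesulfonate of 21 | CC[Si](CC)(CC)O[C@H]1C[C@@](C)(O[Si](CC)(CC)CC)C[C@H]2CC(=O)C(C(OS(C)(=O)=O)CCN(C)C(=O)OC(C)(C)C)[C@]21CCCCl | intermediate (not isolated)
23 | (E)-C8=C9 enone with N(Me)Boc side chain, chloropropyl chain and two triethylsilyl ethers | CC[Si](CC)(CC)O[C@H]1C[C@@](C)(O[Si](CC)(CC)CC)C[C@H]2CC(=O)/C(=C/CCN(C)C(=O)OC(C)(C)C)[C@]21CCCCl | intermediate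
24 | trimethylsilyl carbamate of 25 | CC[Si](CC)(CC)O[C@H]1C[C@@](C)(O[Si](CC)(CC)CC)C[C@H]2CC(=O)/C(=C/CCN(C)C(=O)O[Si](C)(C)C)[C@]21CCCCl | intermediate (not isolated)
25 | secondary amine (NHMe) of the (E)-enone, chloride | CC[Si](CC)(CC)O[C@H]1C[C@@](C)(O[Si](CC)(CC)CC)C[C@H]2CC(=O)/C(=C/CCNC)[C@]21CCCCl | intermediate
26 | secondary amine of the (E)-enone, iodide | CC[Si](CC)(CC)O[C@H]1C[C@@](C)(O[Si](CC)(CC)CC)C[C@H]2CC(=O)/C(=C/CCNC)[C@]21CCCI | intermediate (not isolated)
27 | tricyclic N-methyl azonine, bis(triethylsilyl) ether | CC[Si](CC)(CC)O[C@H]1C[C@@](C)(O[Si](CC)(CC)CC)C[C@H]2CC(=O)/C3=C/CCN(C)CCC[C@@]321 | intermediate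
28 | tricyclic N-methyl azonine diol | O[C@H]1C[C@@](C)(O)C[C@H]2CC(=O)/C3=C/CCN(C)CCC[C@@]321 | intermediate
29 | target diacetate, CNP0386920.1 | CC(=O)O[C@H]1C[C@@](C)(OC(C)=O)C[C@H]2CC(=O)/C3=C/CCN(C)CCC[C@@]321 | target

## Step count and least certain steps

Total: 16 steps. Longest linear sequence: 16 steps, from 5-chloropentan-1-ol (1).

**Step 5 (key step).** The C1 centre steers C16 through a single allylic substituent, so facial discrimination in the alkene insertion may be modest. Insertion of a 1,1-disubstituted alkene may also be slow enough for the cobalt complex to decay. Fallback, from 9 back to 11: the alkyne is capped (LiN(SiMe3)2, Me3SiCl, THF, −78 °C) to give the silyl enyne F1. Its bulky alkyne terminus should clash with a C1 substituent on the concave face and widen the preference for the convex arrangement. Cyclocarbonylation under the step 5 conditions gives the α-silyl enone F2, and protodesilylation (Bu4NF, wet THF, 0 °C) returns to 11.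

**Step 8.** Enolisation may go the wrong way (C8 attacking C3 to a five-membered ring, or the methyl ketone adding to C5), the reversible addition may stall, or the product may lose water to a dienone. Fallback, from 11 back to 16, with no enolate involved: Lemieux–Johnson oxidation is run first to give the keto ether F3. SmI2/MeOH at −78 °C with a neutral work-up keeps the kinetic exo-methylene hydroxy diketone F4. Me2AlCl (CH2Cl2, −78 to 0 °C) then binds the C1 oxygen, chelates the C3 ketone and promotes a type 2 carbonyl–ene cyclisation: the C4 terminus of the C5=C4 alkene adds to C3 and a C6 hydrogen is transferred, giving 16 with the two oxygens cis.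

**Step 11.** Facial selectivity may be poor, because the C8 side chain, expected on the chloropropyl face, partly blocks the face that ring A leaves open. Fallback, from 20 to 21 with no new compound (F0): the stereocontrol is changed from steric approach to catalyst anchoring. A cationic homogeneous catalyst, [Rh(nbd)(dppb)]BF4 or [Ir(cod)(PCy3)(py)]PF6, under H2 in CH2Cl2 is bound by the free C9 hydroxyl and delivers hydrogen from the face that carries the side chain.

**Step 14.** The nine-membered SN2 closure may be slow, so that oligomerisation competes, and any Z-enone from step 12 cannot close. Fallback, from 23 back to 27, by reversible C=N formation instead of SN2: NaI in acetone gives the iodo carbamate F5. A Kornblum-type oxidation with NMO in DMSO gives the aldehyde F6. Me3SiOTf/2,6-lutidine then MeOH frees the amino aldehyde F7, and NaBH(OAc)3/AcOH in dilute ClCH2CH2Cl closes the ring by intramolecular reductive amination.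

**Step 4.** The alkoxide of 7 may attack its own C13 chloride and form a tetrahydropyran in competition with propargylation. Fallback, from 7 to 10, avoiding any alkoxide: Nicholas etherification. The preformed hexacarbonyldicobalt complex of propargyl alcohol F8 (from prop-2-yn-1-ol and Co2(CO)8) is ionised with BF3·OEt2 in CH2Cl2 at −20 °C and trapped by 7. This gives complex 10 directly, which enters the NMO stage of step 5.

## Further compounds

F1 | step 5 | (4S)-8-chloro-2-methyl-5-methylidene-4-{[3-(trimethylsilyl)prop-2-yn-1-yl]oxy}oct-1-ene | C[Si](C)(C)C#CCO[C@@H](CC(C)=C)C(=C)CCCCl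
F2 | step 5 | 6-trimethylsilyl derivative of 11 (silyl group on the enone α-carbon C6) | C=C(C)C[C@@H]1OCC2=C([Si](C)(C)C)C(=O)C[C@@]12CCCCl
F3 | step 8 | (3S,3aR)-3a-(3-chloropropyl)-3-(2-oxopropyl)-1,3,3a,4-tetrahydro-5H-cyclopenta[c]furan-5-one | CC(=O)C[C@@H]1OCC2=CC(=O)C[C@@]12CCCCl
F4 | step 8 | (4R)-4-(3-chloropropyl)-4-[(1S)-1-hydroxy-3-oxobutyl]-3-methylidenecyclopentan-1-one | CC(=O)C[C@H](O)[C@]1(CCCCl)CC(=O)CC1=C
F0 | step 11 | none | none
F5 | step 14 | iodo analogue of 23 (C13–I) | CC[Si](CC)(CC)O[C@H]1C[C@@](C)(O[Si](CC)(CC)CC)C[C@H]2CC(=O)/C(=C/CCN(C)C(=O)OC(C)(C)C)[C@]21CCCI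
F6 | step 14 | C13 aldehyde analogue of 23 | CC[Si](CC)(CC)O[C@H]1C[C@@](C)(O[Si](CC)(CC)CC)C[C@H]2CC(=O)/C(=C/CCN(C)C(=O)OC(C)(C)C)[C@]21CCC=O
F7 | step 14 | amino aldehyde (NHMe, C13 aldehyde) | CC[Si](CC)(CC)O[C@H]1C[C@@](C)(O[Si](CC)(CC)CC)C[C@H]2CC(=O)/C(=C/CCNC)[C@]21CCC=O
F8 | step 4 | hexacarbonyldicobalt complex of prop-2-yn-1-ol | O=C=[Co]12(=C=O)(=C=O)[Co]3(=C=O)(=C=O)(=C=O)C1([H])C23CO
A1 | alternative 1 | 14,15-didehydro target | CC(=O)O[C@H]1C[C@@](C)(OC(C)=O)C[C@H]2CC(=O)/C3=C/CCN(C)C/C=C\[C@@]321
A2 | alternative 1 | metathesis precursor with C16 vinyl and N-allyl groups (free base) | CC(=O)O[C@H]1C[C@@](C)(OC(C)=O)C[C@H]2CC(=O)/C(=C/CCN(C)CC=C)[C@]21C=C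
A3 | alternative 2 | ring A-fused 2,2-dichlorocyclopentanone | C1=C[C@@](C)(O[Si](CC)(CC)CC)C[C@H]2CC(=O)C(Cl)(Cl)[C@]21CCCCl
A4 | alternative 2 | ring A-fused 2,2-dichlorocyclobutanone | C1=C[C@@](C)(O[Si](CC)(CC)CC)C[C@H]2C(=O)C(Cl)(Cl)[C@]21CCCCl
A5 | alternative 3 | ring A cyclohexene with C1 silyloxy, C16 formyl and C5 ester | CC(C)(C)[Si](C)(C)O[C@H]1C=C(C)C[C@@H](C(=O)OC)[C@]1(C=O)CCCCl
A6 | alternative 3 | (E)-1-(tert-butyldimethylsilyloxy)-3-methylbuta-1,3-diene | C=C(C)/C=C/O[Si](C)(C)C(C)(C)C
A7 | alternative 3 | methyl (Z)-6-chloro-3-formylhex-2-enoate | COC(=O)/C=C(\C=O)CCCCl
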